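(The runs were generated by integration on assumed constants; scatter was added.)

Each closed vessel on the bench starts with L and Z, and L leaves it as E.

| flask | L | Z | remark | time |
|---|---|---|---|---|
| epsilon | 2.2 M | 9.2 mM | run made earlier |  |
| delta | 2.2 M | 120 mM | run made earlier |  |
| beta | 1.1 M | 55 mM | run made earlier |  |
| west | 1.5 M | 120 mM |  | 3.0 h |
| south-west | 2.2 M | 55 mM |  | 3.0 h |
| south | 0.80 M | 200 mM |  | 3.0 h |
| north-west | 2.2 M | 20 mM |  | 3.0 h |
| south-east | 2.2 M | 15 mM |  | 3.0 h |

| run | time / h | E / % | L / % |
|---|---|---|---|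
| epsilon | 0.250 | 1.5 | 99.3 |
| epsilon | 0.833 | 2.8 | 96.9 |
| epsilon | 1.33 | 4.5 | 93.3 |
| epsilon | 2.00 | 5.6 | 90.2 |
| epsilon | 3.00 | 5.1 | 86.0 |
| delta | 0.250 | 6.8 | 92.6 |
| delta | 0.417 | 13.3 | 85.2 |
| delta | 0.833 | 29.2 | 63.9 |
| delta | 1.50 | 40.6 | 41.2 |
| delta | 3.00 | 42.5 | 21.8 |
| beta | 0.667 | 7.3 | 90.5 |
| beta | 1.33 | 16.9 | 79.6 |
| beta | 2.00 | 21.7 | 68.8 |
| beta | 2.50 | 25.1 | 64.2 |
| beta | 3.00 | 26.1 | 58.9 |

(each reading ± 0.5 percentage points)

- the earlier runs were read with a standard deviation of 0.5 percentage points

1. all flasks from highest to lowest amount of E, in percent of the L charged, at 3.0 h (west / south-west / south / north-west / south-east)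
2. the amount of E, in percent of the L charged of the flask you put first, at 3.0 h
3. the amount of E, in percent of the L charged of the flask you put last, at 3.0 h

The scale has its zero where every L consumed still stands as E, so that L and E add up to the charge. The shortfall S is what the readings show below that zero, and in the delta run it grows from 18.2% at 1.50 h to 35.7% at 3.00 h. Dividing that growth by [L]₀, by the time between and by the logarithmic mean of the product of the fractions E and L, taken as falling by a steady factor, gives the reading κ = 0.420 L mol⁻¹ h⁻¹, the loss constant, where the forecast's fit over all three runs has 0.36.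

Whoever takes over the south flask finds E and L draining at a pace κ[L]₀ of 0.336 h⁻¹, a pseudo-first-order constant, which is a third of the 0.924 h⁻¹ in delta at equal fractions. Scaled on delta's course, S in south is estimated at about 13.0% at 3.0 h, which would leave L and E together near 87.0%. The forecast gives south > west > south-west > north-west > south-east, with 54% first and 9% last, on the ground that “Low [L] spares E from loss”; its south figures, E and 30% of L, add to 84.0%.

The flasks give south > west > south-west > north-west > south-east, with 54.7% in south and 8.06% in south-east, so the forecast held.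

    L + Z → Q + E (k = 0.00570 L mol⁻¹ min⁻¹)
    L + Q → E + Q, rate k2*[Q]*[L] (k = 0.450 L mol⁻¹ min⁻¹)
    L + E → X (k = 0.00340 L mol⁻¹ min⁻¹)
    Q → G (k = 0.0340 min⁻¹)

In south, X, counted as two and so equal to S, grows by 9.2 points between 1.50 h and 3.00 h, where κ with the logarithmic mean gives 9.3 points. The neighbour is south-east read at 12 h, where E has gone from 8.06% to 0.861% and L from 78.1% to 65.1%. Over that stretch κ gives 20 points, and X in that flask rises by 20 points.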